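**Retrosynthetic overview**

- Lepidine C (13) is traced back to its bis(N-SEM) derivative 12 (SEM = 2-(trimethylsilyl)ethoxymethyl), then to bis-acetate 11 and bis-carbinol 10, which carry an oxygen on each bridging carbon.
- Key disconnection: the two CH(OH)–C2 bonds of 10. Each imidazole is attached through C2, the carbon between N1 and N3, to a single bridging carbon on a benzene ring (on ring A ortho to the ether oxygen and meta to OMe; on ring B meta to the ether oxygen). Both bridging carbons can therefore be formyl carbons of dialdehyde 3, and both imidazoles come from one C2-lithiated N-SEM imidazole 8.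
- Dialdehyde 3 is cut at the ring A C–O bond of the diaryl ether (SNAr of fluoro aldehyde 1 by phenol 2); 8 comes from imidazole 4 by SEM protection and C2 lithiation.
- No ring is formed. All four rings are bought; the ether link between rings A and B is made first, then both imidazole rings are attached in one operation.

Key step: step 3

Remark: the target has no stereocentre and the two N–H tautomers of each imidazole are equivalent, so N-protection raises no regiochemical question. The two carbinol centres made in step 3 are carried as a mixture of diastereomers and removed in step 5.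

**Route**

Step 1
Reactants: 1 2-fluoro-5-methoxybenzaldehyde; 2 3-hydroxybenzaldehyde
Product: 3 2-(3-formylphenoxy)-5-methoxybenzaldehyde
Conditions: K2CO3, DMAc, 140 °C, N2
Reagents that add atoms: none
Why: Nucleophilic aromatic substitution (SNAr): the ortho formyl group stabilises the Meisenheimer intermediate and fluoride is the best leaving group for addition–elimination, so the phenoxide of 2 should displace it despite the deactivating para methoxy group, and neither aldehyde can enolise.

Step 2
Reactants: 4 imidazole; 5 2-(trimethylsilyl)ethoxymethyl chloride (SEMCl)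
Product: 7 1-SEM-imidazole (1-{[2-(trimethylsilyl)ethoxy]methyl}-1H-imidazole), via sodium imidazolide 6 (not isolated)
Conditions: NaH, THF, 0 °C; then 5, 0 °C → rt
Reagents that add atoms: none
Why: N-alkylation (SN2 at the chloromethyl ether) of the imidazolide anion, whose two nitrogens are equivalent, so only one product can form.

Step 3
Reactants: 7 1-SEM-imidazole; 3 2-(3-formylphenoxy)-5-methoxybenzaldehyde
Product: 10 bis-carbinol {2-[3-(hydroxy(1-SEM-imidazol-2-yl)methyl)phenoxy]-5-methoxyphenyl}(1-SEM-imidazol-2-yl)methanol (mixture of diastereomers), via 2-lithio-1-SEM-imidazole 8 (not isolated), via dilithium bis-alkoxide 9 (not isolated)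
Conditions: 7 (2.5 equiv), n-BuLi (2.4 equiv), THF, −78 °C; then 3, −78 → 0 °C; then H2O
Reagents that add atoms: none
Why: n-BuLi removes the C2 proton of 7, the most acidic ring proton because the carbanion sits between both nitrogens and the lithium is held by the SEM oxygen, to give 8, and two molecules of 8 add to the two formyl carbons of 3 to give the dilithium bis-alkoxide 9, which water protonates to 10. The closest known reaction type is the 1,2-addition of C2-lithiated N-protected imidazoles to aromatic aldehydes. No ring is closed; two C–C bonds are made. The two carbinol stereocentres form without control, which is accepted because step 5 removes both. The step needs site selectivity of metalation (C2 over C5), secured by the acidity of C2 and the coordinating SEM group at −78 °C, and complete reaction at both formyl groups, secured by the excess of 8 and by the absence of enolisable or otherwise acidic protons in 3.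

Step 4
Reactants: 10 bis-carbinol
Product: 11 bis-acetate of 10 (both carbinol oxygens acetylated; mixture of diastereomers)
Conditions: Ac2O, pyridine, DMAP (cat.), CH2Cl2, 0 °C → rt
Reagents that add atoms: acetic anhydride, CC(=O)OC(C)=O
Why: DMAP-catalysed O-acylation of two secondary benzylic alcohols; any acetyl group taken up at the imidazole N3 is itself an acyl donor and is lost on aqueous work-up.

Step 5
Reactants: 11 bis-acetate
Product: 12 bis(N-SEM) lepidine C (1-SEM-2-{5-methoxy-2-[3-((1-SEM-imidazol-2-yl)methyl)phenoxy]benzyl}imidazole)
Conditions: H2 (3 atm), 10% Pd/C, AcOH–EtOH, 40 °C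
Reagents that add atoms: none
Why: Catalytic hydrogenolysis of two activated C–OAc bonds, each on a carbon bearing an aryl and a heteroaryl ring; acetic acid protonates the imidazole nitrogens so they should not poison the palladium, the aryl ethers and SEM groups should be inert, and both stereocentres disappear.

Step 6
Reactants: 12 bis(N-SEM) lepidine C
Product: 13 lepidine C (2-{5-methoxy-2-[3-(1H-imidazol-2-ylmethyl)phenoxy]benzyl}-1H-imidazole)
Conditions: 3 M aq. HCl, EtOH, 80 °C; then aq. NaHCO3
Reagents that add atoms: none
Why: Acid-catalysed hydrolysis of the two N,O-acetal (SEM) groups, a standard N-SEM deprotection of imidazoles; the diaryl ether, the aryl methyl ether and the 2-benzylimidazole units are stable to hot dilute HCl, and neutralisation gives the free base.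

**Compound list**

1 | 2-fluoro-5-methoxybenzaldehyde | COc1ccc(F)c(C=O)c1 | starting material
2 | 3-hydroxybenzaldehyde | O=Cc1cccc(O)c1 | starting material
3 | 2-(3-formylphenoxy)-5-methoxybenzaldehyde | COc1ccc(Oc2cccc(C=O)c2)c(C=O)c1 | intermediate
4 | imidazole | c1c[nH]cn1 | starting material
5 | 2-(trimethylsilyl)ethoxymethyl chloride (SEMCl) | C[Si](C)(C)CCOCCl | starting material
6 | sodium imidazolide (formed in the flask) | [Na+].c1c[n-]cn1 | intermediate
7 | 1-{[2-(trimethylsilyl)ethoxy]methyl}-1H-imidazole (1-SEM-imidazole) | C[Si](C)(C)CCOCn1ccnc1 | intermediate
8 | 2-lithio-1-SEM-imidazole (formed in the flask) | [Li]c1nccn1COCC[Si](C)(C)C | intermediate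
9 | dilithium bis-alkoxide of 10 (formed in the flask, mixture of diastereomers) | COc1ccc(Oc2cccc(C([O-])c3nccn3COCC[Si](C)(C)C)c2)c(C([O-])c2nccn2COCC[Si](C)(C)C)c1.[Li+].[Li+] | intermediate
10 | {2-[3-(hydroxy(1-SEM-imidazol-2-yl)methyl)phenoxy]-5-methoxyphenyl}(1-SEM-imidazol-2-yl)methanol (bis-carbinol, mixture of diastereomers) | COc1ccc(Oc2cccc(C(O)c3nccn3COCC[Si](C)(C)C)c2)c(C(O)c2nccn2COCC[Si](C)(C)C)c1 | intermediate
11 | bis-acetate of 10 (mixture of diastereomers) | COc1ccc(Oc2cccc(C(OC(C)=O)c3nccn3COCC[Si](C)(C)C)c2)c(C(OC(C)=O)c2nccn2COCC[Si](C)(C)C)c1 | intermediate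
12 | bis(N-SEM) lepidine C | COc1ccc(Oc2cccc(Cc3nccn3COCC[Si](C)(C)C)c2)c(Cc2nccn2COCC[Si](C)(C)C)c1 | intermediate
13 | lepidine C | COc1ccc(Oc2cccc(Cc3ncc[nH]3)c2)c(Cc2ncc[nH]2)c1 | target

**Step count**

Total steps: 6. Longest linear sequence: 5 steps (steps 1, 3, 4, 5, 6; the branch from imidazole, steps 2, 3, 4, 5, 6, is equally long).

**Steps most likely to fail**

1. Step 5 (double hydrogenolysis). The basic imidazole nitrogens may bind to the palladium surface and stop the reaction after one or neither C–O cleavage, or the acetates may solvolyse back to carbinols instead of being reduced. Fallback: radical deoxygenation, setting out from bis-carbinol 10 and replacing steps 4 and 5. Both hydroxyl groups are converted with O-phenyl chlorothionoformate and DMAP in MeCN at rt into the bis(O-phenyl thionocarbonate) F1. F1 is then reduced with Bu3SnH and AIBN in toluene at 110 °C (Barton–McCombie deoxygenation; each intermediate radical is stabilised by an aryl and an imidazolyl ring). This should give 12, where the route is rejoined for step 6.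

2. Step 1 (SNAr). The methoxy group para to fluorine lowers the electrophilicity of the carbon under attack, so substitution may be slow and overtaken by base-induced disproportionation or degradation of the aldehydes at the temperature required. Fallback: copper-catalysed Ullmann-type diaryl ether coupling, which does not depend on an electron-poor ring and is helped by an ortho carbonyl group. It sets out from 2, which is coupled with commercial 2-bromo-5-methoxybenzaldehyde (COc1ccc(Br)c(C=O)c1) using CuI, N,N-dimethylglycine and Cs2CO3 in dioxane at 90 °C. It gives 3 directly and rejoins the route at step 3; no compound outside the list is made (F0: none).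

3. Step 3 (double addition). The lithio reagent may be lost by protonation before it adds, or the mono-adduct may separate as a poorly soluble lithium alkoxide so that the second formyl group reacts incompletely, leaving mixtures that are hard to purify as diastereomers. Fallback: the same two benzylic carbon–C2 bonds are made with reversed polarity by Negishi coupling, setting out from 3 and rejoining at 12, so that steps 3 to 5 are replaced.
   - Reduction of 3 with NaBH4 in MeOH at 0 °C gives the diol [2-(3-(hydroxymethyl)phenoxy)-5-methoxyphenyl]methanol F2.
   - SOCl2 in CH2Cl2 with catalytic DMF converts F2 into 2-(chloromethyl)-1-[3-(chloromethyl)phenoxy]-4-methoxybenzene F3.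
   - Zinc insertion (Zn dust, LiCl, THF, 25 °C) gives the bis(benzylzinc chloride) F4, which is used without isolation.
   - 2-Bromo-1-SEM-imidazole F5 is made from commercial 2-bromo-1H-imidazole and 5 with NaH in THF.
   - Coupling of F4 with F5 using Pd(OAc)2 and SPhos in THF at 25–50 °C should give 12.

**Further compounds**

F1 | step 5 | bis(O-phenyl thionocarbonate) of bis-carbinol 10 (mixture of diastereomers) | COc1ccc(Oc2cccc(C(OC(=S)Oc3ccccc3)c3nccn3COCC[Si](C)(C)C)c2)c(C(OC(=S)Oc2ccccc2)c2nccn2COCC[Si](C)(C)C)c1
F0 | step 1 | none | none
F2 | step 3 | [2-(3-(hydroxymethyl)phenoxy)-5-methoxyphenyl]methanol | COc1ccc(Oc2cccc(CO)c2)c(CO)c1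
F3 | step 3 | 2-(chloromethyl)-1-[3-(chloromethyl)phenoxy]-4-methoxybenzene | COc1ccc(Oc2cccc(CCl)c2)c(CCl)c1
F4 | step 3 | bis(benzylzinc chloride) derived from F3 (formed in the flask) | COc1ccc(Oc2cccc(C[Zn]Cl)c2)c(C[Zn]Cl)c1
F5 | step 3 | 2-bromo-1-{[2-(trimethylsilyl)ethoxy]methyl}-1H-imidazole | C[Si](C)(C)CCOCn1ccnc1Br
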